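The route cuts ring A of the flavone at C5–O and C4a–C4. The C5 hydroxyl and the C4 carbonyl sit on the adjacent carbons C5 and C4a, with the C8a oxygen flanking C4a, and this ortho pair is read as an aryne that has taken up a carboxylic acid. In one operation a 3-alkoxybenzyne inserts into the C(=O)–O bond of a (Z)-α-methoxycinnamic acid that already holds C2, C3 with its methoxy group, C4 and ring B. This gives the hydroxychalcone framework without closing a ring. The precursors are a 2-silylaryl triflate with a MOM ether next to silicon and the bis-benzylated acid. Ring C is closed afterwards through O1–C2.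

Key step: step 8

Assumption: flavone numbering (O1, C2–C4, C4a, C5–C8, C8a, ring B primed) is used for the atoms of all intermediates, and bromination of 1 is taken to occur at C2 between hydroxyl and formyl, as with isovanillin, to be confirmed by NOE before the material is carried on.

Step 1
Reactants: 1 3-hydroxy-4,5-dimethoxybenzaldehyde
Product: 2 2-bromo-3-hydroxy-4,5-dimethoxybenzaldehyde
Conditions: Br2, NaOAc, AcOH, rt
Reagents that add atoms: bromine, BrBr
Why: Electrophilic aromatic bromination of the phenol should place the halogen at C2, ortho to the hydroxyl and para to the C5 methoxy group, while NaOAc buffers the hydrogen bromide.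

Step 2
Reactants: 2 2-bromo-3-hydroxy-4,5-dimethoxybenzaldehyde
Product: 3 2-bromo-4,5-dimethoxy-3-(methoxymethoxy)benzaldehyde
Conditions: MOMCl, i-Pr2NEt, CH2Cl2, 0 °C to rt
Reagents that add atoms: chloromethyl methyl ether, COCCl
Why: Williamson-type O-alkylation of the phenol with the reactive chloromethyl ether gives a MOM acetal that later tolerates n-BuLi, fluoride and heat.

Step 3
Reactants: 3 2-bromo-4,5-dimethoxy-3-(methoxymethoxy)benzaldehyde
Product: 5 2-bromo-4,5-dimethoxy-3-(methoxymethoxy)phenol, via aryl formate 4 (not isolated)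
Conditions: mCPBA, CH2Cl2, rt; then K2CO3, MeOH, rt
Reagents that add atoms: mCPBA, OOC(=O)c1cccc(Cl)c1
Why: Baeyer–Villiger (Dakin-type) oxidation, in which the electron-rich aryl group para to a methoxy donor migrates, gives the formate, which mild methanolysis cleaves; a peracid is used because the ring has no free ortho or para hydroxyl for the alkaline peroxide variant.

Step 4
Reactants: 5 2-bromo-4,5-dimethoxy-3-(methoxymethoxy)phenol
Product: 9 4,5-dimethoxy-3-(methoxymethoxy)-2-(trimethylsilyl)phenyl trifluoromethanesulfonate, via silyl ether 6 (not isolated), via aryllithium 7 (not isolated), via lithium silylphenoxide 8 (not isolated)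
Conditions: HMDS, THF, 70 °C, then evaporate; n-BuLi, THF, −78 °C; Tf2O, −78 °C to rt
Reagents that add atoms: HMDS, C[Si](C)(C)N[Si](C)(C)C; triflic anhydride, O=S(=O)(OS(=O)(=O)C(F)(F)F)C(F)(F)F
Why: O-silylation, bromine–lithium exchange and a 1,3 O→C silyl shift (retro-Brook rearrangement) put silicon on the carbon between the two oxygens, and the lithium phenoxide is trapped as the triflate, the standard entry to Kobayashi-type aryne precursors from 2-bromophenols.

Step 5
Reactants: 10 2,3-dihydroxybenzaldehyde
Product: 11 2,3-bis(benzyloxy)benzaldehyde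
Conditions: BnBr, K2CO3, DMF, 60 °C
Reagents that add atoms: benzyl bromide, BrCc1ccccc1
Why: Williamson etherification of both phenols installs benzyl groups that leave in the final hydrogenolysis together with the one on the C5 oxygen.

Step 6
Reactants: 11 2,3-bis(benzyloxy)benzaldehyde; 12 methyl 2-(dimethoxyphosphoryl)-2-methoxyacetate
Product: 13 methyl (Z)-3-[2,3-bis(benzyloxy)phenyl]-2-methoxyprop-2-enoate
Conditions: NaH, THF, 0 °C to rt
Reagents that add atoms: none
Why: Horner–Wadsworth–Emmons olefination with the α-methoxyphosphonate should favour the Z alkene (aryl trans to the ester), any E isomer being removed by chromatography, and the alkene geometry is erased in any case when ring C is formed.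

Step 7
Reactants: 13 methyl (Z)-3-[2,3-bis(benzyloxy)phenyl]-2-methoxyprop-2-enoate
Product: 14 (Z)-3-[2,3-bis(benzyloxy)phenyl]-2-methoxyprop-2-enoic acid
Conditions: LiOH, THF/MeOH/H2O, rt; then 1 M HCl, 0 °C
Reagents that add atoms: lithium hydroxide, [Li+].[OH-]
Why: Saponification of the methyl ester leaves the captodative enol ether and the benzyl ethers untouched, since both are inert to hydroxide and to a brief cold acidification.

Step 8
Reactants: 9 4,5-dimethoxy-3-(methoxymethoxy)-2-(trimethylsilyl)phenyl trifluoromethanesulfonate; 14 (Z)-3-[2,3-bis(benzyloxy)phenyl]-2-methoxyprop-2-enoic acid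
Product: 17 (Z)-3-[2,3-bis(benzyloxy)phenyl]-1-[6-hydroxy-3,4-dimethoxy-2-(methoxymethoxy)phenyl]-2-methoxyprop-2-en-1-one, via aryne 15 (not isolated), via aryl anion ester 16 (not isolated)
Conditions: CsF, THF, 125 °C, sealed tube (9 in slight excess)
Reagents that add atoms: none
Why: Fluoride attacks silicon of 9 and triflate leaves to give the aryne, whose C–O bond at the future C8a polarises the triple bond so that the cesium carboxylate of 14 adds at the remote carbon (future C5) and the charge develops next to the MOM ether (future C4a). This aryl anion attacks its own ester carbonyl through a four-membered tetrahedral intermediate, which opens to the C5 phenoxide and the C4 ketone, an anionic ortho-Fries-type 1,3 O→C acyl shift; the closest known reaction is the fluoride-induced insertion of arynes into the C–O bond of carboxylic acids, cinnamic acids included, which gives o-hydroxyaryl ketones. No ring is closed and no stereocentre is formed, and the Z alkene of the acid is carried over unchanged. The step needs a single orientation of addition across the aryne, which the one alkoxy flank (MOM ether on one side, hydrogen on the other) secures by the usual 3-alkoxyaryne rule, and it needs acyl transfer to outrun protonation of the aryl anion, which the aprotic medium and the high temperature favour. The α-methoxy group and the ortho-substituted, electron-rich ring B make the enone a poor acceptor, so the new C5 phenoxide should not add to the β-carbon, and any such reversible oxa-Michael closure would be undone under the basic benzylation of step 9.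

Step 9
Reactants: 17 (Z)-3-[2,3-bis(benzyloxy)phenyl]-1-[6-hydroxy-3,4-dimethoxy-2-(methoxymethoxy)phenyl]-2-methoxyprop-2-en-1-one
Product: 18 (Z)-1-[6-(benzyloxy)-3,4-dimethoxy-2-(methoxymethoxy)phenyl]-3-[2,3-bis(benzyloxy)phenyl]-2-methoxyprop-2-en-1-one
Conditions: BnBr, K2CO3, DMF, 50 °C
Reagents that add atoms: benzyl bromide, BrCc1ccccc1
Why: Williamson benzylation of the hydrogen-bonded C5 phenol blocks this oxygen so that only the C8a oxygen can later close ring C, and under carbonate any oxa-Michael adduct through C5–O equilibrates with the open phenoxide and is drained by alkylation.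

Step 10
Reactants: 18 (Z)-1-[6-(benzyloxy)-3,4-dimethoxy-2-(methoxymethoxy)phenyl]-3-[2,3-bis(benzyloxy)phenyl]-2-methoxyprop-2-en-1-one
Product: 19 (Z)-1-[6-(benzyloxy)-2-hydroxy-3,4-dimethoxyphenyl]-3-[2,3-bis(benzyloxy)phenyl]-2-methoxyprop-2-en-1-one
Conditions: HCl (cat.), MeOH/THF, 45 °C
Reagents that add atoms: none
Why: Acid-catalysed transacetalisation to methanol removes the MOM group next to the carbonyl while the benzyl ethers hold and the α-methoxy enone resists protonation, because the adjacent carbonyl destabilises the oxocarbenium ion; partial closure to chromanone 20 would be harmless, as 20 is the intermediate of step 11.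

Step 11
Reactants: 19 (Z)-1-[6-(benzyloxy)-2-hydroxy-3,4-dimethoxyphenyl]-3-[2,3-bis(benzyloxy)phenyl]-2-methoxyprop-2-en-1-one
Product: 22 5-(benzyloxy)-2-[2,3-bis(benzyloxy)phenyl]-3,7,8-trimethoxy-4H-chromen-4-one, via chromanone 20 (not isolated), via iodochromanone 21 (not isolated)
Conditions: I2 (0.1 equiv), DMSO, 120 °C
Reagents that add atoms: none
Why: In this iodine–DMSO oxidative cyclisation of a 2'-hydroxychalcone, 6-endo oxa-Michael addition of the C8a hydroxyl to C2 gives the chromanone, α-iodination at C3 and loss of hydrogen iodide give the chromone, and DMSO reoxidises the hydrogen iodide to iodine.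

Step 12
Reactants: 22 5-(benzyloxy)-2-[2,3-bis(benzyloxy)phenyl]-3,7,8-trimethoxy-4H-chromen-4-one
Product: 23 5,2',3'-trihydroxy-3,7,8-trimethoxyflavone
Conditions: H2 (1 atm), 10% Pd/C, EtOAc/MeOH, rt
Reagents that add atoms: none
Why: Catalytic hydrogenolysis cleaves the three benzyl ethers in one operation, while the aryl methyl ethers and the tetrasubstituted C2=C3 bond of the conjugated chromone should not be reduced under these mild conditions.

Compound list
1 | 3-hydroxy-4,5-dimethoxybenzaldehyde | COc1cc(C=O)cc(O)c1OC | starting material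
2 | 2-bromo-3-hydroxy-4,5-dimethoxybenzaldehyde | COc1cc(C=O)c(Br)c(O)c1OC | intermediate
3 | 2-bromo-4,5-dimethoxy-3-(methoxymethoxy)benzaldehyde | COCOc1c(Br)c(C=O)cc(OC)c1OC | intermediate
4 | 2-bromo-4,5-dimethoxy-3-(methoxymethoxy)phenyl formate | COCOc1c(Br)c(OC=O)cc(OC)c1OC | intermediate
5 | 2-bromo-4,5-dimethoxy-3-(methoxymethoxy)phenol | COCOc1c(Br)c(O)cc(OC)c1OC | intermediate
6 | [2-bromo-4,5-dimethoxy-3-(methoxymethoxy)phenoxy]trimethylsilane | COCOc1c(Br)c(O[Si](C)(C)C)cc(OC)c1OC | intermediate
7 | [3,4-dimethoxy-2-(methoxymethoxy)-6-(trimethylsilyloxy)phenyl]lithium | COCOc1c([Li])c(O[Si](C)(C)C)cc(OC)c1OC | intermediate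
8 | lithium 4,5-dimethoxy-3-(methoxymethoxy)-2-(trimethylsilyl)phenolate | COCOc1c([Si](C)(C)C)c([O-])cc(OC)c1OC.[Li+] | intermediate
9 | 4,5-dimethoxy-3-(methoxymethoxy)-2-(trimethylsilyl)phenyl trifluoromethanesulfonate | COCOc1c(OC)c(OC)cc(OS(=O)(=O)C(F)(F)F)c1[Si](C)(C)C | intermediate
10 | 2,3-dihydroxybenzaldehyde | O=Cc1cccc(O)c1O | starting material
11 | 2,3-bis(benzyloxy)benzaldehyde | O=Cc1cccc(OCc2ccccc2)c1OCc1ccccc1 | intermediate
12 | methyl 2-(dimethoxyphosphoryl)-2-methoxyacetate | COC(C(=O)OC)P(=O)(OC)OC | starting material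
13 | methyl (Z)-3-[2,3-bis(benzyloxy)phenyl]-2-methoxyprop-2-enoate | CO/C(=C\c1cccc(OCc2ccccc2)c1OCc1ccccc1)C(=O)OC | intermediate
14 | (Z)-3-[2,3-bis(benzyloxy)phenyl]-2-methoxyprop-2-enoic acid | CO/C(=C\c1cccc(OCc2ccccc2)c1OCc1ccccc1)C(=O)O | intermediate
15 | 4,5-dimethoxy-3-(methoxymethoxy)benzyne (1,2-didehydrobenzene, triple bond between the former triflate and silyl carbons) | COCOC1=C(OC)C(OC)=CC#C1 | intermediate
16 | cesium 6-{[(Z)-3-[2,3-bis(benzyloxy)phenyl]-2-methoxyprop-2-enoyl]oxy}-3,4-dimethoxy-2-(methoxymethoxy)benzen-1-ide | COCOc1c(OC)c(OC)cc(OC(=O)/C(OC)=C/c2cccc(OCc3ccccc3)c2OCc2ccccc2)[c-]1.[Cs+] | intermediate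
17 | (Z)-3-[2,3-bis(benzyloxy)phenyl]-1-[6-hydroxy-3,4-dimethoxy-2-(methoxymethoxy)phenyl]-2-methoxyprop-2-en-1-one | COCOc1c(OC)c(OC)cc(O)c1C(=O)/C(OC)=C/c1cccc(OCc2ccccc2)c1OCc1ccccc1 | intermediate
18 | (Z)-1-[6-(benzyloxy)-3,4-dimethoxy-2-(methoxymethoxy)phenyl]-3-[2,3-bis(benzyloxy)phenyl]-2-methoxyprop-2-en-1-one | COCOc1c(OC)c(OC)cc(OCc2ccccc2)c1C(=O)/C(OC)=C/c1cccc(OCc2ccccc2)c1OCc1ccccc1 | intermediate
19 | (Z)-1-[6-(benzyloxy)-2-hydroxy-3,4-dimethoxyphenyl]-3-[2,3-bis(benzyloxy)phenyl]-2-methoxyprop-2-en-1-one | COc1cc(OCc2ccccc2)c(C(=O)/C(OC)=C/c2cccc(OCc3ccccc3)c2OCc2ccccc2)c(O)c1OC | intermediate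
20 | 5-(benzyloxy)-2-[2,3-bis(benzyloxy)phenyl]-3,7,8-trimethoxychroman-4-one (C2 and C3 configuration not defined, racemic) | COc1cc(OCc2ccccc2)c2c(c1OC)OC(c1cccc(OCc3ccccc3)c1OCc1ccccc1)C(OC)C2=O | intermediate
21 | 5-(benzyloxy)-2-[2,3-bis(benzyloxy)phenyl]-3-iodo-3,7,8-trimethoxychroman-4-one (configuration not defined) | COc1cc(OCc2ccccc2)c2c(c1OC)OC(c1cccc(OCc3ccccc3)c1OCc1ccccc1)C(I)(OC)C2=O | intermediate
22 | 5-(benzyloxy)-2-[2,3-bis(benzyloxy)phenyl]-3,7,8-trimethoxy-4H-chromen-4-one | COc1cc(OCc2ccccc2)c2c(=O)c(OC)c(-c3cccc(OCc4ccccc4)c3OCc3ccccc3)oc2c1OC | intermediate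
23 | 5,2',3'-trihydroxy-3,7,8-trimethoxyflavone | COc1cc(O)c2c(=O)c(OC)c(-c3cccc(O)c3O)oc2c1OC | target

Total step count: 12 (steps 1–4 for the aryne precursor, steps 5–7 for the acid, steps 8–12 after convergence).
Longest linear sequence: 9 steps (steps 1, 2, 3, 4, 8, 9, 10, 11, 12).

Steps most likely to fail

Step 8. The aryl anion may be protonated before acyl transfer, so that the reaction stops at simple O-arylation. The carboxylate may add with the reverse orientation, the product phenoxide may be arylated by a second aryne, or the C5 phenoxide may close onto the enone at 125 °C. The fallback avoids the aryne and sets out from bromophenol 5 and acid 14. Carbodiimide esterification (EDC·HCl, DMAP, CH2Cl2) should give 2-bromo-4,5-dimethoxy-3-(methoxymethoxy)phenyl (Z)-3-[2,3-bis(benzyloxy)phenyl]-2-methoxyprop-2-enoate F1. Bromine–lithium exchange with n-BuLi in THF at −100 °C (Parham-type conditions, where exchange outruns addition to the ester) gives the ortho-lithiated aryl ester F2, the lithium counterpart of 16, with the metal fixed at the future C4a. The same anionic ortho-Fries acyl shift then proceeds at low temperature, and protonation brings the material back to the route at 17.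

Step 11. The oxa-Michael closure onto the hindered, electron-rich α-methoxy enone may be slow. Iodination of the activated C6 position of ring A or acid-induced loss of the C5 benzyl group may then compete at 120 °C. The fallback separates ring closure from dehydrogenation. From 19, base-mediated oxa-Michael closure (NaOAc, EtOH, reflux) gives chromanone 20, isolated this time. Hydride abstraction with DDQ (dioxane, reflux) then dehydrogenates C2–C3 and returns to the route at 22. No compound outside the list arises (F0).

Step 1. Electrophilic attack may compete at C6 (para to the hydroxyl), or a second bromination may occur; either would transpose or spoil the oxygen pattern of ring A. The fallback replaces electrophilic substitution by directed metalation and sets out from 1. MOM protection (MOMCl, i-Pr2NEt, CH2Cl2) gives 3,4-dimethoxy-5-(methoxymethoxy)benzaldehyde F3. Lithium N-methylpiperazide in THF masks the formyl group in the flask as the lithium α-amino alkoxide F4. n-BuLi then removes the proton at C2, the only free position ortho to the MOM ether and also next to the alkoxide, to give the aryllithium F5. 1,2-Dibromotetrachloroethane transfers bromine to give the brominated amino alkoxide F6, and aqueous work-up releases the aldehyde, which rejoins the route at 3.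

Further compounds
F1 | step 8 | 2-bromo-4,5-dimethoxy-3-(methoxymethoxy)phenyl (Z)-3-[2,3-bis(benzyloxy)phenyl]-2-methoxyprop-2-enoate | COCOc1c(Br)c(OC(=O)/C(OC)=C/c2cccc(OCc3ccccc3)c2OCc2ccccc2)cc(OC)c1OC
F2 | step 8 | [6-{[(Z)-3-[2,3-bis(benzyloxy)phenyl]-2-methoxyprop-2-enoyl]oxy}-3,4-dimethoxy-2-(methoxymethoxy)phenyl]lithium | COCOc1c([Li])c(OC(=O)/C(OC)=C/c2cccc(OCc3ccccc3)c2OCc2ccccc2)cc(OC)c1OC
F0 | step 11 | none | none
F3 | step 1 | 3,4-dimethoxy-5-(methoxymethoxy)benzaldehyde | COCOc1cc(C=O)cc(OC)c1OC
F4 | step 1 | lithium [3,4-dimethoxy-5-(methoxymethoxy)phenyl](4-methylpiperazin-1-yl)methanolate | COCOc1cc(C([O-])N2CCN(C)CC2)cc(OC)c1OC.[Li+]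
F5 | step 1 | lithium [2-lithio-4,5-dimethoxy-3-(methoxymethoxy)phenyl](4-methylpiperazin-1-yl)methanolate | COCOc1c([Li])c(C([O-])N2CCN(C)CC2)cc(OC)c1OC.[Li+]
F6 | step 1 | lithium [2-bromo-4,5-dimethoxy-3-(methoxymethoxy)phenyl](4-methylpiperazin-1-yl)methanolate | COCOc1c(Br)c(C([O-])N2CCN(C)CC2)cc(OC)c1OC.[Li+]
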